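**Plan**

Chalcone numbering: ring B = C1–C6 (C1 bears Cβ, C2 OMe, C3 and C4 OH, C5 the 1,1-dimethylallyl group); ring A = C1'–C6'.
Cuts: (a) C5–C(CH3)2, back to an O4-prenyl ether ([3,3] shift); (b) C1'–C(=O) and O2–CH3 together, which folds O2–C2–C1–Cβ=Cα–C(=O) back into a lactone.
Enabling feature: O2, C2, C1, Cβ, Cα and the carbonyl carbon form a ring-opened, O-methylated α-pyrone fused to ring B. With O3 and O4 this is 7,8-dihydroxycoumarin (daphnetin, 1), whose lactone already tells O2 apart from O3 and O4.
Forward: 1 → 7-O-prenyl ether → 8-O-MOM ether → 4-(MOMO)phenyllithium opens the pyranone at the lactone carbonyl, the released phenoxide is methylated in the same flask and the Z-enone is equilibrated to E (ring A joined, enone and O2-methyl ether formed together) → Claisen shift O4 → C5 → removal of two MOM groups.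
Stereochemistry: no stereocentre; the (E)-alkene is set under thermodynamic control in the key step and is not touched again.

Key step: step 3

Remark: the target is achiral, so "single enantiomer" is read as the (E)-isomer drawn; 1-bromo-4-(methoxymethoxy)benzene is taken as a catalogue compound; MOM = methoxymethyl, prenyl = 3-methylbut-2-en-1-yl.

**Route**

Step 1
Reactants: 1 daphnetin (7,8-dihydroxy-2H-chromen-2-one); 2 prenyl bromide (1-bromo-3-methylbut-2-ene)
Product: 3 8-hydroxy-7-(3-methylbut-2-en-1-yloxy)-2H-chromen-2-one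
Conditions: NaHCO3 (1.5 equiv), 2 (1.1 equiv), DMF, 40 °C
Reagents that add atoms: none
Why: Williamson etherification under pKa control: the 7-OH is conjugated through C4a and C4=C3 with the lactone carbonyl (a vinylogous acid) and should be the only phenol deprotonated by hydrogencarbonate, so the SN2 reaction takes place at O7, as in the known 4-O-selective alkylation of 3,4-dihydroxybenzaldehyde.

Step 2
Reactants: 3 8-hydroxy-7-(3-methylbut-2-en-1-yloxy)-2H-chromen-2-one
Product: 4 8-(methoxymethoxy)-7-(3-methylbut-2-en-1-yloxy)-2H-chromen-2-one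
Conditions: MOMCl (2 equiv), iPr2NEt (3 equiv), CH2Cl2, 0 °C → reflux
Reagents that add atoms: chloromethyl methyl ether (MOMCl), COCCl
Why: Standard MOM protection of a phenol with MOMCl and Hünig's base; it masks O8 (the future O3) so that in step 3 only the newly freed oxygen can be methylated, and the lactone and prenyl ether are inert.

Step 3
Reactants: 4 8-(methoxymethoxy)-7-(3-methylbut-2-en-1-yloxy)-2H-chromen-2-one; 5 1-bromo-4-(methoxymethoxy)benzene
Product: 10 (2E)-3-[2-methoxy-3-(methoxymethoxy)-4-(3-methylbut-2-en-1-yloxy)phenyl]-1-[4-(methoxymethoxy)phenyl]prop-2-en-1-one, via aryllithium 6 (not isolated), via lithium lactolate 7 (not isolated), via lithium (Z)-phenoxide 8 (not isolated), via (Z)-chalcone 9 (not isolated)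
Conditions: 5 (1.1 equiv), t-BuLi (2.2 equiv), THF, −78 °C; cannulate into 4, THF, −78 → 0 °C; DMPU, MeI (5 equiv), rt; work-up; then I2 (5 mol %), CH2Cl2, daylight, rt
Reagents that add atoms: iodomethane, CI
Why: Proposed new method: the hard aryllithium 6 adds 1,2 to the lactone carbonyl C2 of coumarin 4 to give the cyclic lactolate 7, which should persist at −78 °C and so shield the carbonyl from a second addition; on warming it collapses with cleavage of the C2–O1 bond to the (Z)-enone phenoxide 8, and MeI/DMPU methylates this phenoxide oxygen (coumarin O1 = chalcone O2), the only free oxygen nucleophile in the molecule. The closest known reaction types are the addition of aryl Grignard or aryllithium reagents to coumarins on the way to 2-arylbenzopyrylium (flavylium) salts and the alkaline ring opening/O-methylation of coumarins to 2-methoxycinnamates; what is new is the capture of the open form in one flask after a carbon nucleophile. No ring is closed: the pyranone ring is opened, which joins ring A, unveils the enone and distinguishes O2 (methylated) from O3 and O4. No stereocentre is formed; the coumarin hands on a Z double bond, and iodine-atom catalysis (reversible addition of I• across Cα=Cβ) should equilibrate 9 to the more stable E-enone 10. The step needs 1,2- over 1,4-addition and mono- over double addition: the 7-alkoxy donor, conjugated through C4a and C4=C3, lowers the acceptor character of the unsaturated lactone at C4, inverse addition keeps 6 from being in excess, and the opened ketone is a deactivated vinylogous carboxylate of the ortho-phenoxide. Methylation at the phenoxide and not at the lactolate oxygen is expected because the conjugated open phenoxide is the more stable form in the dipolar medium.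

Step 4
Reactants: 10 (2E)-3-[2-methoxy-3-(methoxymethoxy)-4-(3-methylbut-2-en-1-yloxy)phenyl]-1-[4-(methoxymethoxy)phenyl]prop-2-en-1-one
Product: 12 (2E)-3-[4-hydroxy-2-methoxy-3-(methoxymethoxy)-5-(2-methylbut-3-en-2-yl)phenyl]-1-[4-(methoxymethoxy)phenyl]prop-2-en-1-one, via ortho-dienone 11 (not isolated)
Conditions: EtOH–H2O (4:1), degassed, sealed tube, 130 °C
Reagents that add atoms: none
Why: Aromatic Claisen rearrangement: the O4-prenyl ether can shift only to C5, the one ortho carbon that carries hydrogen (C3 bears OMOM), which places the quaternary C(CH3)2CH=CH2 carbon on the ring with allylic inversion; tautomerisation of dienone 11 restores the arene, and the water-accelerated variant keeps the temperature low enough for the enone and the MOM acetals.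

Step 5
Reactants: 12 (2E)-3-[4-hydroxy-2-methoxy-3-(methoxymethoxy)-5-(2-methylbut-3-en-2-yl)phenyl]-1-[4-(methoxymethoxy)phenyl]prop-2-en-1-one
Product: 13 (2E)-3-[3,4-dihydroxy-2-methoxy-5-(2-methylbut-3-en-2-yl)phenyl]-1-(4-hydroxyphenyl)prop-2-en-1-one (target)
Conditions: conc. HCl (cat.), MeOH, 40 °C, under Ar
Reagents that add atoms: none
Why: Acid-catalysed methanolysis of the two aryl MOM acetals (standard MOM cleavage); under these mild conditions the monosubstituted alkene of the 1,1-dimethylallyl group should not be protonated, and the E-enone, the aryl methyl ether and the catechol (kept under argon) are stable.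

**Compound list**

1 | daphnetin (7,8-dihydroxy-2H-chromen-2-one) | O=C1C=Cc2ccc(O)c(O)c2O1 | starting material
2 | prenyl bromide (1-bromo-3-methylbut-2-ene) | CC(C)=CCBr | starting material
3 | 8-hydroxy-7-(3-methylbut-2-en-1-yloxy)-2H-chromen-2-one | O=C1C=Cc2ccc(OCC=C(C)C)c(O)c2O1 | intermediate
4 | 8-(methoxymethoxy)-7-(3-methylbut-2-en-1-yloxy)-2H-chromen-2-one | O=C1C=Cc2ccc(OCC=C(C)C)c(OCOC)c2O1 | intermediate
5 | 1-bromo-4-(methoxymethoxy)benzene | COCOc1ccc(Br)cc1 | starting material
6 | [4-(methoxymethoxy)phenyl]lithium | [Li]c1ccc(OCOC)cc1 | intermediate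
7 | lithium 8-(methoxymethoxy)-2-[4-(methoxymethoxy)phenyl]-7-(3-methylbut-2-en-1-yloxy)-2H-chromen-2-olate (racemic at C2) | [Li]OC1(c2ccc(OCOC)cc2)C=Cc2ccc(OCC=C(C)C)c(OCOC)c2O1 | intermediate
8 | lithium 6-(methoxymethoxy)-2-{(1Z)-3-[4-(methoxymethoxy)phenyl]-3-oxoprop-1-en-1-yl}-5-(3-methylbut-2-en-1-yloxy)phenolate | [Li]Oc1c(/C=C\C(=O)c2ccc(OCOC)cc2)ccc(OCC=C(C)C)c1OCOC | intermediate
9 | (2Z)-3-[2-methoxy-3-(methoxymethoxy)-4-(3-methylbut-2-en-1-yloxy)phenyl]-1-[4-(methoxymethoxy)phenyl]prop-2-en-1-one | COc1c(/C=C\C(=O)c2ccc(OCOC)cc2)ccc(OCC=C(C)C)c1OCOC | intermediate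
10 | (2E)-3-[2-methoxy-3-(methoxymethoxy)-4-(3-methylbut-2-en-1-yloxy)phenyl]-1-[4-(methoxymethoxy)phenyl]prop-2-en-1-one | COc1c(/C=C/C(=O)c2ccc(OCOC)cc2)ccc(OCC=C(C)C)c1OCOC | intermediate
11 | (2E)-3-[6-methoxy-5-(methoxymethoxy)-3-(2-methylbut-3-en-2-yl)-4-oxocyclohexa-1,5-dien-1-yl]-1-[4-(methoxymethoxy)phenyl]prop-2-en-1-one (racemic at ring C3) | C=CC(C)(C)C1C=C(/C=C/C(=O)c2ccc(OCOC)cc2)C(OC)=C(OCOC)C1=O | intermediate
12 | (2E)-3-[4-hydroxy-2-methoxy-3-(methoxymethoxy)-5-(2-methylbut-3-en-2-yl)phenyl]-1-[4-(methoxymethoxy)phenyl]prop-2-en-1-one | C=CC(C)(C)c1cc(/C=C/C(=O)c2ccc(OCOC)cc2)c(OC)c(OCOC)c1O | intermediate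
13 | (2E)-3-[3,4-dihydroxy-2-methoxy-5-(2-methylbut-3-en-2-yl)phenyl]-1-(4-hydroxyphenyl)prop-2-en-1-one | C=CC(C)(C)c1cc(/C=C/C(=O)c2ccc(O)cc2)c(OC)c(O)c1O | target

**Summary**

Total step count: 5.
Longest linear sequence: 5 steps (1 → 3 → 4 → 10 → 12 → 13).

**Steps most likely to fail**

1. Step 3 (proposed new method). The lactolate may open too early, so that a second aryllithium adds to the unmasked ketone. Conjugate addition at C4 may compete. Methylation may occur on the closed lactolate instead of the open phenoxide, which would lead to flavylium-type material on work-up.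

2. Step 4. Prolonged heating of the polyfunctional chalcone may degrade the enone. The newly formed ortho-(1,1-dimethylallyl)phenol may react on, by abnormal Claisen isomerisation or by addition of O4–H to the vinyl group. The prenyl ether may also ionise with loss of the prenyl group. The fallback moves the sigmatropic step to the robust coumarin stage, sets out from 4 and comes back at 13. Heating 4 (PhNEt2, 190 °C) should give, by way of ortho-dienone F1, the phenol F2 (C8 is blocked by OMOM, so C6 is the only ortho carbon with hydrogen). MOMCl/iPr2NEt gives the bis-MOM coumarin F3. F3 is carried through the sequence of step 3 (aryllithium 6; DMPU/MeI; I2), by way of lactolate F4, (Z)-phenoxide F5 and (Z)-chalcone F6, to the tris-MOM (E)-chalcone F7. Acid methanolysis as in step 5 then gives 13.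

3. Step 1. Discrimination between O7 and O8 may be insufficient, with alkylation at both oxygens or competing C-alkylation of the ambident phenoxide. The fallback avoids phenoxide formation altogether, sets out from 1 and comes back at 3. A Mitsunobu etherification with 3-methylbut-2-en-1-ol (PPh3, DIAD, THF, 0 °C → rt) should engage only the more acidic 7-OH; no new compound arises (F0).

**Further compounds**

F1 | step 4 | 8-(methoxymethoxy)-6-(2-methylbut-3-en-2-yl)-6H-chromene-2,7-dione | C=CC(C)(C)C1C=C2C=CC(=O)OC2=C(OCOC)C1=O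
F2 | step 4 | 7-hydroxy-8-(methoxymethoxy)-6-(2-methylbut-3-en-2-yl)-2H-chromen-2-one | C=CC(C)(C)c1cc2C=CC(=O)Oc2c(OCOC)c1O
F3 | step 4 | 7,8-bis(methoxymethoxy)-6-(2-methylbut-3-en-2-yl)-2H-chromen-2-one | C=CC(C)(C)c1cc2C=CC(=O)Oc2c(OCOC)c1OCOC
F4 | step 4 | lithium 7,8-bis(methoxymethoxy)-2-[4-(methoxymethoxy)phenyl]-6-(2-methylbut-3-en-2-yl)-2H-chromen-2-olate | [Li]OC1(c2ccc(OCOC)cc2)C=Cc2cc(C(C)(C)C=C)c(OCOC)c(OCOC)c2O1
F5 | step 4 | lithium 5,6-bis(methoxymethoxy)-2-{(1Z)-3-[4-(methoxymethoxy)phenyl]-3-oxoprop-1-en-1-yl}-4-(2-methylbut-3-en-2-yl)phenolate | [Li]Oc1c(/C=C\C(=O)c2ccc(OCOC)cc2)cc(C(C)(C)C=C)c(OCOC)c1OCOC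
F6 | step 4 | (2Z)-3-[2-methoxy-3,4-bis(methoxymethoxy)-5-(2-methylbut-3-en-2-yl)phenyl]-1-[4-(methoxymethoxy)phenyl]prop-2-en-1-one | COc1c(/C=C\C(=O)c2ccc(OCOC)cc2)cc(C(C)(C)C=C)c(OCOC)c1OCOC
F7 | step 4 | (2E)-3-[2-methoxy-3,4-bis(methoxymethoxy)-5-(2-methylbut-3-en-2-yl)phenyl]-1-[4-(methoxymethoxy)phenyl]prop-2-en-1-one | COc1c(/C=C/C(=O)c2ccc(OCOC)cc2)cc(C(C)(C)C=C)c(OCOC)c1OCOC
F0 | step 1 | none | none
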